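The numbers in the tables were computed from invented constants.

I counted what was missing.

common to all: substrate 10 mM
- noon: precatalyst 4.4 mol%; temperature −20 °C; the very flask that is asked about, followed so far
- dawn: precatalyst 8.8 mol%; temperature −25 °C; run made earlier
- flask: precatalyst 4.4 mol%; temperature −20 °C; time 3.0 h

| run | time / min | target / % | substrate / % |
|---|---|---|---|
| noon | 20.0 | 7.1 | 84.7 |
| noon | 40.0 | 19.3 | 52.7 |
| noon | 60.0 | 34.0 | 13.6 |
| noon | 80.0 | 36.1 | 0.2 |
| noon | 90.0 | 36.3 | 0 |
| noon | 120 | 36.1 | 1.1 |
| noon | 150 | 36.5 | 0.1 |
| dawn | 0.833 | 0.8 | 99.6 |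
| dawn | 2.50 | 0.1 | 100.8 |
| dawn | 5.00 | 0 | 98.6 |
| dawn | 6.00 | 0.4 | 99.9 |
| dawn | 10.0 | 1.3 | 98.0 |
| dawn | 12.0 | 1.7 | 96.2 |
| dawn | 15.0 | 2.9 | 94.5 |

(standard deviation of a reading: 0.5 percentage points)

- north-east: change nothing and wait 1.5 h more
- south: at 3.0 h take out 90% of the target then present, then wait 1.5 h
- west: at 3.0 h raise the temperature by 20 K, then wait 1.5 h
- north-west: at 3.0 h add precatalyst, 100% of the amount charged, then wait 1.5 h

* target, in percent of the substrate first charged, at 3.0 h
* which option adds most target ("none" when 2 percentage points or less is all one gets) (north-east / south / west / north-west / none)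
* target present, with what was taken out counted in, in percent of the substrate first charged, after south
* target present, with what was taken out counted in, in percent of the substrate first charged, after west

- target taken out counts as made
- additions bring no volume worth counting

In the noon run, this very flask, I set two amounts side by side: target, and the missing part M, which is the charge less substrate and target. Their ratio r = M/target read 1.15 at 20.0 min, and 1.75 at 90.0 min, with substrate at 0%. A fixed split keeps r steady, but r rose. A one-way loss goes on eating target, but target stayed flat up to 150 min. So I took target and M for a reversible pair standing at a balance (an equilibrium), with target holding the share 1/(1+r), or 36.3%.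

That was my figure for the flask at 3.0 h. Taking out 90% of it removes 32.7%, and the remaining 67.3% should divide again in the same ratio, which gives 57.1% in all. The noon ratio had arrived by 80.0 min, sooner than the 1.5 h of waiting. I expected no gain from waiting or from precatalyst, with substrate read at 0% at 90.0 min in the noon run. Warming moves a balance, but these readings did not tell me how far, so I left west open and committed to south.

The forecast, which differed from my reckoning on south, gave 36.3% now, 36.3% after south, 36.3% after west and best none, on the ground that “nothing suggests a reservoir feeding it”.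

The flask gave 35.7% at 3.0 h, 56.4% after south, 73.3% after west, and best west.

    substrate + free catalyst → catalyst intermediate A (k = 1400 M⁻¹ min⁻¹, Ea = 35.0 kJ mol⁻¹)
    catalyst intermediate A ⇌ catalyst intermediate B (K = 20.0, k = 2.10 min⁻¹, Ea = 73.0 kJ mol⁻¹, ΔH = −27.0 kJ mol⁻¹)
    catalyst intermediate B → free catalyst + target (k = 1.30 min⁻¹, Ea = 62.0 kJ mol⁻¹)
    precatalyst ⇌ free catalyst (K = 2.40, k = 0.0240 min⁻¹, Ea = 76.0 kJ mol⁻¹, ΔH = 25.0 kJ mol⁻¹)
    target ⇌ isomer of the product (K = 1.80, k = 0.220 min⁻¹, Ea = 74.0 kJ mol⁻¹, ΔH = −46.0 kJ mol⁻¹)
    (constants at −20 °C)

M was the isomer of the product, 64.3% against 35.7% of target in this flask at 180 min. South gained 21 percentage points, against the 21 points I had reckoned, and west gained more, 38 points, leaving r at 0.364. The same flask run at −5 °C had 0% of its substrate left at 180 min, and isomer of the product at 34.6% against target at 65.4%. Its r was 0.529, lower than the 1.75 read in the noon run, and its target stood at 65.4%.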